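Numbering: C1 (quaternary, CH3), C2, C3, C4 (isopropyl carbinol), C5 (fusion CH), C6 (angelate), C7, C8 (CH3)/C9 (epoxide), C10 (carbinol). β is the face of the C1 methyl group, so the target is 4β-OH, 5α-H, 6α-OAng, 8α,9α-epoxy, 10α-OH.
Retrosynthesis: cut C10–H, the C6 ester and the epoxide oxygen; then remove C9 (cut C8–C9 and C9–C10, restore C8–C10); then cut C4–isopropyl, C3–C4 of the five-membered ring, C6–O, C1–C2 and C1–CH3.
Enabling feature: without C9 the seven-membered ring becomes the six-membered ring C10–C8–C7–C6–C5–C1. This ring has a carbonyl carbon beside a methyl-bearing carbon and a carbon substituent on C5, which is the ring of (R)-carvone. C1 is quaternary, so a C10 ketone can enolise only toward C8, the bond that must accept C9.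
Forward order: carvone ring, C1 quaternary centre (two alkylations), C6 oxygen, five-membered ring by metathesis (trans-hydrindane), isopropyl at C4, six- to seven-membered ring enlargement, then epoxide, angelate and C10 reduction.
Stereochemistry: C5 comes from (R)-carvone and its isopropenyl group steers C1 and C6. The β angular methyl steers C4. The chair-like seven-membered ring exposes the α face of C8=C9 and, once the α epoxide is in place, the β face of C10=O. The Z alkene comes from angelic acid.
Key step: step 12

Remark on the chemistry: centres that are erased later (C1 after the first alkylation, the side-chain oxirane carbon, the chlorine-bearing C8) are carried as mixtures and drawn without configuration.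

Step 1
Reactants: 1 (R)-carvone; 2 iodomethane
Product: 4 6-methylcarvone (both C1 epimers), via lithium dienolate 3 (not isolated)
Conditions: LiN(iPr)2, THF, −78 °C; then 2, −78 → 0 °C
Reagents that add atoms: iodomethane 2, CI
Why: Kinetic α′-deprotonation of the cross-conjugated enone followed by SN2 methylation (enolate alkylation) is the standard first alkylation of carvone, and the configuration created at C1 is irrelevant because step 2 flattens this carbon again.

Step 2
Reactants: 4 6-methylcarvone; 5 allyl bromide
Product: 7 (5S,6S)-6-allyl-2,6-dimethyl-5-(prop-1-en-2-yl)cyclohex-2-en-1-one (C1: CH3 β and allyl α; C5: isopropenyl β), via methylated lithium dienolate 6 (not isolated)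
Conditions: LiN(iPr)2, THF, −78 °C; then 5, DMPU, −78 → 0 °C
Reagents that add atoms: allyl bromide 5, C=CCBr
Why: In this second enolate alkylation the planar C1=C10 dienolate should be attacked on the face opposite to the neighbouring β isopropenyl group at C5, so C2 ends α and the methyl group β, which is the trans relationship between C2 and C4 that the ring fusion needs; a simple allyl halide also avoids the tandem double Michael reaction that acrylates undergo with this dienolate.

Step 3
Reactants: 7 allyl methyl carvone
Product: 8 triethylsilyl dienol ether (C10(OSiEt3)=C8–C7=C6)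
Conditions: Et3SiOTf, Et3N, CH2Cl2, 0 °C
Reagents that add atoms: triethylsilyl triflate, CC[Si](CC)(CC)OS(=O)(=O)C(F)(F)F
Why: This is soft enolisation with a silyl triflate and an amine, and since C1 carries no hydrogen the O-silylated enone can lose a proton only from C6, which should give the linearly conjugated silyl dienol ether as a single regioisomer.

Step 4
Reactants: 8 triethylsilyl dienol ether
Product: 9 6α-hydroxy enone (OH trans to the isopropenyl group)
Conditions: mCPBA (1.0 equiv), CH2Cl2–hexane, −20 °C; aqueous work-up
Reagents that add atoms: 3-chloroperbenzoic acid, OOC(=O)c1cccc(Cl)c1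
Why: In this vinylogous Rubottom oxidation the peracid should take the open C6=C7 end of the electron-rich diene in preference to the tetrasubstituted C8=C10 bond beside quaternary C1 and long before the two isolated alkenes, the allylic epoxide collapses to the enone with loss of silicon, and oxygen arrives anti to the adjacent β isopropenyl group, which sets the 6α configuration.

Step 5
Reactants: 9 6α-hydroxy enone
Product: 10 6α-tert-butyldimethylsilyl ether
Conditions: t-BuMe2SiOTf, 2,6-lutidine, CH2Cl2, 0 °C
Reagents that add atoms: tert-butyldimethylsilyl triflate, CC(C)(C)[Si](C)(C)OS(=O)(=O)C(F)(F)F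
Why: Silyl triflate silylation is the usual protection of a hindered secondary allylic alcohol and stops base-induced isomerisation of the γ-hydroxy enone.

Step 6
Reactants: 10 6α-silyl ether
Product: 12 C4 methyl ketone (acetyl β on C5), via side-chain epoxide 11 (not isolated)
Conditions: mCPBA (1.05 equiv), CH2Cl2, 0 °C; crude, then H5IO6, THF–H2O, 0 °C → rt
Reagents that add atoms: 3-chloroperbenzoic acid, OOC(=O)c1cccc(Cl)c1; water, O
Why: Prilezhaev epoxidation distinguishes the electron-richer 1,1-disubstituted alkene from the monosubstituted allyl group and from the electron-poor enone, and periodic acid hydrolyses the oxirane and cleaves the glycol (Malaprade cleavage) to the methyl ketone under conditions too mild to enolise C5.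

Step 7
Reactants: 12 C4 methyl ketone
Product: 14 terminal tert-butyldimethylsilyl enol ether (C4(OSi)=CH2), via terminal lithium enolate 13 (not isolated)
Conditions: LiN(iPr)2 (1.1 equiv), THF, −78 °C; then t-BuMe2SiOTf, −78 °C
Reagents that add atoms: tert-butyldimethylsilyl triflate, CC(C)(C)[Si](C)(C)OS(=O)(=O)C(F)(F)F
Why: In this kinetic enolate formation and O-silylation the amide base should remove a proton from the exposed methyl group and not from C5–H buried between C1 and C6, the enone offers no α′ hydrogen, and the terminal enolate cannot expel the C6 silyloxy group.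

Step 8
Reactants: 14 terminal silyl enol ether
Product: 16 trans-hydrindene-4,10-dione (1β-CH3, 5α-H, 6α-OSi, C7=C8), via bicyclic silyl enol ether 15 (not isolated)
Conditions: second-generation Grubbs catalyst (H2IMes)(PCy3)Cl2Ru=CHPh (5 mol %), toluene (dilute), 80 °C; then THF, AcOH, Bu4NF (1.1 equiv each), 0 °C
Reagents that add atoms: none
Why: Ring-closing metathesis of a silyl enol ether with a terminal alkene, a known route to carbocyclic silyl enol ethers, should join C3 to C4 as a five-membered ring because both arms sit equatorial and trans on the conformer that also keeps the C6 silyl ether equatorial, and buffered fluoride then protonates C3, so the C5 hydrogen of the only kinetically stable trans-fused ketone is never touched.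

Step 9
Reactants: 16 trans-hydrindene-4,10-dione; 17 isopropylmagnesium chloride
Product: 18 4β-hydroxy-4α-isopropyl trans-hydrindenone
Conditions: 17 (1.5 equiv), CeCl3 (anhydrous), THF, −78 °C
Reagents that add atoms: isopropylmagnesium chloride 17, CC(C)[Mg]Cl
Why: In this organocerium 1,2-addition the weakly basic reagent suppresses enolisation and β-hydride reduction of the cyclopentanone, the conjugated C10 carbonyl between quaternary C1 and the C8 methyl group is far less electrophilic, and the axial β methyl group on C1 lies directly over the β face of C4, so the isopropyl group should enter from the α face and the hydroxyl group end β.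

Step 10
Reactants: 18 tertiary alcohol
Product: 19 4β-triethylsilyl ether
Conditions: Et3SiOTf, 2,6-lutidine, CH2Cl2, 0 °C → rt
Reagents that add atoms: triethylsilyl triflate, CC[Si](CC)(CC)OS(=O)(=O)C(F)(F)F
Why: A silyl triflate with a hindered pyridine base is the standard way to silylate a tertiary alcohol and removes the acidic hydrogen before the hydride and zinc reagents.

Step 11
Reactants: 19 bis-silyl enone
Product: 21 trans-hydrindanone trimethylsilyl enol ether (C8=C10–OSiMe3), via lithium enolate 20 (not isolated)
Conditions: LiBH(s-Bu)3 (1.1 equiv), THF, −78 °C; then Me3SiCl, Et3N, −78 → 0 °C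
Reagents that add atoms: chlorotrimethylsilane, C[Si](C)(C)Cl
Why: In this conjugate hydride reduction with in situ O-silylation the bulky borohydride cannot reach the carbonyl carbon flanked by C1 and C8 and should add to C7, a hydride (unlike a dissolving metal) does not expel the C6 oxygen, and trapping the regiodefined enolate gives the C8=C10 enol ether, the only one possible beside quaternary C1.

Step 12
Reactants: 21 trimethylsilyl enol ether; 22 diiodomethane
Product: 25 trans-hydroazulenone (C8=C9–C10=O, 6α-OSi-t-BuMe2, 4β-OSiEt3), via siloxycyclopropane 23 (not isolated), via β-chloro ketone 24 (not isolated)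
Conditions: Et2Zn, 22, CH2Cl2, 0 °C → rt; crude, then FeCl3 (2.5 equiv), pyridine, DMF, 0 °C → rt; crude, then NaOAc, MeOH, reflux
Reagents that add atoms: diiodomethane 22, ICI
Why: The zinc carbenoid made from Et2Zn and 22 adds its methylene (C9) in one concerted step across the electron-rich C8=C10 enol ether (Simmons–Smith reaction in the Furukawa form), closing the three-membered ring by [2+1] cycloaddition from the α face, away from the axial C1 methyl group, and forming C8–C9 and C9–C10. FeCl3 then takes the place of silicon on the cyclopropanol oxygen, one-electron oxidation by trivalent iron gives an oxy radical whose β-scission breaks the shared C8–C10 bond, restores the C10 carbonyl group and leaves a tertiary C8 radical, and this radical takes chlorine from a second FeCl3 to give 24. NaOAc removes HCl by an E1cB path through the C9 enolate, the only enolate this ketone can form, so the alkene ends at C8=C9 in conjugation. The closest known reaction is the Ito–Saegusa one-carbon ring expansion of cyclic silyl enol ethers, and the seven-membered ring therefore arises by enlargement of the six-membered ring through fragmentation of the bicyclo[4.1.0]heptane and not by an end-to-end cyclisation with its medium-ring penalty. No stereocentre of 25 is made here, since the configurations created at C8 and C10 in 23 and at C8 in 24 are erased, while C1, C4, C5 and C6 are spectators. The step needs a single enol ether regioisomer and cleavage of the inner instead of an outer cyclopropane bond, and the substrate secures both, because quaternary C1 leaves enolisation toward C8 as the only option and the C8 methyl group makes the inner scission the one that yields a tertiary radical and releases the strain of the fused system.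

Step 13
Reactants: 25 trans-hydroazulenone
Product: 26 8α,9α-epoxy-10-ketone
Conditions: 30 % H2O2, aq NaOH, MeOH, 0 °C → rt
Reagents that add atoms: hydrogen peroxide, OO
Why: In this Weitz–Scheffer epoxidation hydroperoxide should add to C8 from the α face, the outer face of the folded cycloheptenone, because the axial C1 methyl group and the axial C6 hydrogen close the β face, the peroxy enolate closes on the same face and so sets C8 and C9 together, and silyloxide at C6 is too poor a leaving group for vinylogous elimination.

Step 14
Reactants: 26 epoxy ketone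
Product: 27 4β,6α-dihydroxy-8α,9α-epoxy-10-ketone
Conditions: Bu4NF, THF, 0 °C → rt
Reagents that add atoms: none
Why: Fluoride-induced desilylation frees both alcohols in one operation, and because the ketone has no enolisable hydrogen (C1 quaternary, C9 an oxirane CH) the basic fluoride can neither epimerise nor eliminate.

Step 15
Reactants: 27 dihydroxy epoxy ketone; 28 angelic acid
Product: 29 6α-angelate of the epoxy ketone
Conditions: 28, 2,4,6-trichlorobenzoyl chloride, Et3N, toluene, rt; then 27, 80 °C
Reagents that add atoms: angelic acid 28, C/C=C(/C)C(=O)O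
Why: Yamaguchi-type mixed-anhydride acylation without a nucleophilic catalyst is the usual way to make angelates without Z to E isomerisation, only the secondary equatorial C6 hydroxyl group should react while the tertiary C4 hydroxyl group is inert, and keeping C10 as a ketone removes any competition from a C10 hydroxyl group.

Step 16
Reactants: 29 angelate epoxy ketone
Product: 30 target
Conditions: NaBH4, CeCl3·7H2O, MeOH, −40 °C
Reagents that add atoms: none
Why: In this Luche-type reduction the α epoxide holds the seven-membered ring in the chair in which its oxygen points outward, the C1–C5 bond then stands perpendicular to the C10 carbonyl on the α side, so hydride should enter antiperiplanar to it from the β face, between the C1 methyl group and C2 and away from the oxirane oxygen, giving the 10α alcohol cis to the epoxide, while ester, oxirane and angelate alkene are inert.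

Compound list
1 | (R)-carvone | CC1=CC[C@H](CC1=O)C(C)=C | starting material
2 | iodomethane | CI | starting material
3 | lithium dienolate of 1 (C1=C10), not isolated | [Li+].[O-]C1=C[C@H](C(C)=C)CC=C1C | intermediate
4 | (5R)-2,6-dimethyl-5-(prop-1-en-2-yl)cyclohex-2-en-1-one (6-methylcarvone, both C1 epimers) | O=C1C(C)=CC[C@@H](C(C)=C)C1C | intermediate
5 | allyl bromide | C=CCBr | starting material
6 | lithium dienolate of 4, not isolated | [Li+].[O-]C1=C(C)[C@H](C(C)=C)CC=C1C | intermediate
7 | (5S,6S)-6-allyl-2,6-dimethyl-5-(prop-1-en-2-yl)cyclohex-2-en-1-one (C1 CH3 β, allyl α, C5 isopropenyl β) | O=C1C(C)=CC[C@@H](C(C)=C)[C@]1(C)CC=C | intermediate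
8 | triethylsilyl dienol ether of 7 (C10(OSiEt3)=C8–C7=C6) | CC[Si](CC)(CC)OC1=C(C)C=C[C@@H](C(C)=C)[C@]1(C)CC=C | intermediate
9 | 6α-hydroxy derivative of 7 (OH trans to isopropenyl) | O=C1C(C)=C[C@H](O)[C@@H](C(C)=C)[C@]1(C)CC=C | intermediate
10 | 6α-tert-butyldimethylsilyl ether of 9 | O=C1C(C)=C[C@H](O[Si](C)(C)C(C)(C)C)[C@@H](C(C)=C)[C@]1(C)CC=C | intermediate
11 | 10 with the isopropenyl group epoxidised (both oxirane epimers), not isolated | O=C1C(C)=C[C@H](O[Si](C)(C)C(C)(C)C)[C@@H](C2(C)CO2)[C@]1(C)CC=C | intermediate
12 | C4 methyl ketone (acetyl β on C5, allyl α on C1, 6α-silyl ether) | O=C1C(C)=C[C@H](O[Si](C)(C)C(C)(C)C)[C@@H](C(C)=O)[C@]1(C)CC=C | intermediate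
13 | terminal lithium enolate of 12, not isolated | O=C1C(C)=C[C@H](O[Si](C)(C)C(C)(C)C)[C@@H](C(=C)[O-])[C@]1(C)CC=C.[Li+] | intermediate
14 | terminal tert-butyldimethylsilyl enol ether of 12 | O=C1C(C)=C[C@H](O[Si](C)(C)C(C)(C)C)[C@@H](C(=C)O[Si](C)(C)C(C)(C)C)[C@]1(C)CC=C | intermediate
15 | trans-fused bicyclic silyl enol ether (C3=C4–OSi), not isolated | CC(C)(C)[Si](C)(C)O[C@H]1C=C(C)C(=O)[C@@]2(C)CC=C(O[Si](C)(C)C(C)(C)C)[C@H]12 | intermediate
16 | trans-hydrindene-4,10-dione (1β-CH3, 5α-H, 6α-silyl ether, C7=C8) | CC(C)(C)[Si](C)(C)O[C@H]1C=C(C)C(=O)[C@@]2(C)CCC(=O)[C@H]12 | intermediate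
17 | isopropylmagnesium chloride | CC(C)[Mg]Cl | starting material
18 | 4β-hydroxy-4α-isopropyl trans-hydrindenone | CC(C)(C)[Si](C)(C)O[C@H]1C=C(C)C(=O)[C@@]2(C)CC[C@@](O)(C(C)C)[C@H]12 | intermediate
19 | 4β-triethylsilyl ether of 18 | CC(C)(C)[Si](C)(C)O[C@H]1C=C(C)C(=O)[C@@]2(C)CC[C@@](O[Si](CC)(CC)CC)(C(C)C)[C@H]12 | intermediate
20 | lithium C8=C10 enolate, not isolated | [Li+].CC(C)(C)[Si](C)(C)O[C@H]1CC(C)=C([O-])[C@@]2(C)CC[C@@](O[Si](CC)(CC)CC)(C(C)C)[C@H]12 | intermediate
21 | trans-hydrindanone trimethylsilyl enol ether (precursor of the key step) | CC(C)(C)[Si](C)(C)O[C@H]1CC(C)=C(O[Si](C)(C)C)[C@@]2(C)CC[C@@](O[Si](CC)(CC)CC)(C(C)C)[C@H]12 | intermediate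
22 | diiodomethane | ICI | starting material
23 | siloxycyclopropane (C9 methylene α, C8 CH3 and C10 OSiMe3 β), not isolated | CC(C)(C)[Si](C)(C)O[C@H]1C[C@@]2(C)C[C@@]2(O[Si](C)(C)C)[C@@]3(C)CC[C@@](O[Si](CC)(CC)CC)(C(C)C)[C@H]13 | intermediate
24 | 8-chloro-8-methyl cycloheptanone (both C8 epimers), not isolated | CC(C)(C)[Si](C)(C)O[C@H]1CC(C)(Cl)CC(=O)[C@@]2(C)CC[C@@](O[Si](CC)(CC)CC)(C(C)C)[C@H]12 | intermediate
25 | trans-hydroazulenone with C8=C9–C10=O (product of the key step) | CC(C)(C)[Si](C)(C)O[C@H]1CC(C)=CC(=O)[C@@]2(C)CC[C@@](O[Si](CC)(CC)CC)(C(C)C)[C@H]12 | intermediate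
26 | 8α,9α-epoxy-10-ketone | CC(C)(C)[Si](C)(C)O[C@H]1C[C@@]2(C)O[C@H]2C(=O)[C@@]2(C)CC[C@@](O[Si](CC)(CC)CC)(C(C)C)[C@H]12 | intermediate
27 | 4β,6α-dihydroxy-8α,9α-epoxy-10-ketone | O[C@H]1C[C@@]2(C)O[C@H]2C(=O)[C@@]2(C)CC[C@@](O)(C(C)C)[C@H]12 | intermediate
28 | angelic acid, (Z)-2-methylbut-2-enoic acid | C/C=C(/C)C(=O)O | starting material
29 | 6α-angelate of 27 | C/C=C(/C)C(=O)O[C@H]1C[C@@]2(C)O[C@H]2C(=O)[C@@]2(C)CC[C@@](O)(C(C)C)[C@H]12 | intermediate
30 | target | C/C=C(/C)C(=O)O[C@H]1C[C@@]2(C)O[C@H]2[C@@H](O)[C@@]2(C)CC[C@@](O)(C(C)C)[C@H]12 | target

Total step count: 16. Longest linear sequence: 16 steps from (R)-carvone; all other inputs are commercial and used as bought.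

Steps most likely to fail

1. Step 12.
What may go wrong: the zinc carbenoid may transfer its methylene too slowly to the tetrasubstituted enol ether wedged between quaternary C1 and the C8 methyl group, so Lewis-acidic zinc iodide strips the enol silyl group first. In the iron stage, acid-induced loss of the C4 or C6 silyl ether, or protolytic opening of an outer cyclopropane bond, may compete with the oxidative fragmentation.
Fallback: keep the C9 insertion but change the carbene and the opening mode. Starting from 21, dibromocarbene (CHBr3, KOt-Bu, pentane, −20 °C), which is smaller and more electrophilic, should give the dibromo(siloxy)cyclopropane F1. Warming in toluene with pyridine triggers the 2π-electrocyclic cyclopropyl-to-allyl cation opening, which can only break C8–C10, and loss of silicon gives the 9-bromo enone F2. Hydrodebromination (Bu3SnH, Pd(PPh3)4, THF) comes back to the route at 25.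

2. Step 9.
What may go wrong: deprotonation of the crowded cyclopentanone instead of addition, followed by epimerisation at C5 to the more stable cis fusion or β-elimination of the C6 silyloxy group. β-Hydride transfer from the branched reagent may also compete.
Fallback: starting from 16, the flatter sp2 nucleophile isopropenylmagnesium bromide with CeCl3 (THF, −78 °C), which cannot transfer a β-hydride, should give the 4α-isopropenyl carbinol F3 by the same α-face attack. Homogeneous hydrogenation (H2, RhCl(PPh3)3, benzene) saturates a 1,1-disubstituted alkene and leaves a trisubstituted enone alone, and it comes back to the route at 18.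

3. Step 16.
What may go wrong: poor facial selectivity of hydride delivery if the ring populates a boat-like conformer in which the C1 methyl group, not C5, stands perpendicular to the carbonyl group.
Fallback: set C10 by reagent control before the epoxide, and let the new hydroxyl group place the oxygen.
- Starting from 25, Bu4NF should give the dihydroxy enone F4.
- The mixed-anhydride acylation of step 15 should give the angelate enone F5.
- Corey–Bakshi–Shibata reduction ((S)-methyl oxazaborolidine, catecholborane, toluene, −78 °C, with C1 as the large and C9 as the small flank) should give the 10α allylic alcohol F6.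
- Hydroxyl-directed epoxidation (VO(acac)2, t-BuOOH, CH2Cl2, 0 °C) delivers oxygen syn to the 10α hydroxyl group and comes back to the route at 30.

Further compounds
F1 | step 12 | dibromo(siloxy)cyclopropane (CBr2 bridge α across C8–C10) | CC(C)(C)[Si](C)(C)O[C@H]1C[C@@]2(C)C(Br)(Br)[C@@]2(O[Si](C)(C)C)[C@@]3(C)CC[C@@](O[Si](CC)(CC)CC)(C(C)C)[C@H]13
F2 | step 12 | 9-bromo enone (9-bromo derivative of 25) | CC(C)(C)[Si](C)(C)O[C@H]1CC(C)=C(Br)C(=O)[C@@]2(C)CC[C@@](O[Si](CC)(CC)CC)(C(C)C)[C@H]12
F3 | step 9 | 4α-isopropenyl carbinol (4β-hydroxy-4α-(prop-1-en-2-yl) trans-hydrindenone) | CC(C)(C)[Si](C)(C)O[C@H]1C=C(C)C(=O)[C@@]2(C)CC[C@@](O)(C(C)=C)[C@H]12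
F4 | step 16 | dihydroxy enone (4β,6α-dihydroxy trans-hydroazulenone) | O[C@H]1CC(C)=CC(=O)[C@@]2(C)CC[C@@](O)(C(C)C)[C@H]12
F5 | step 16 | angelate enone (6α-angelate of F4) | C/C=C(/C)C(=O)O[C@H]1CC(C)=CC(=O)[C@@]2(C)CC[C@@](O)(C(C)C)[C@H]12
F6 | step 16 | 10α allylic alcohol (8,9-ene, 6α-angelate, 4β-OH) | C/C=C(/C)C(=O)O[C@H]1CC(C)=C[C@@H](O)[C@@]2(C)CC[C@@](O)(C(C)C)[C@H]12
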